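**Retrosynthetic overview**

- The route rests on ring D (C1'–C4', C4a', C8a'), which holds a single alkene, C3'(CH3)=C4'. That alkene is conjugated with aromatic ring C and lies away from the trans C1'(OH)/C2'(acetyl) pair, so ring D is opened there by ring-closing metathesis into a C4a' vinyl group and a C2' isopropenyl group.
- The diene comes from an auxiliary-controlled anti-aldol between a biaryl 2-silyloxy-6-vinylbenzaldehyde and the N-(3-methylbut-3-enoyl) oxazolidinone, then Weinreb amide and methyl ketone formation.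
- The C7–C7' biaryl bond is made by Suzuki–Miyaura coupling of a 7-borylated 2-acetyl-1,8-dihydroxy-3-methylnaphthalene with 3-bromo-6-ethenyl-2-hydroxybenzaldehyde.
- Ring order: rings B and C are bought as benzenes, ring A is annulated onto ring B by a toluate-anion annulation, and ring D is closed last.

Key step: step 16

Numbering: naphthalene half C1–C8a (ring A = C1–C4, C4a, C8a; ring B = C4a–C8a); dihydronaphthalene half C1'–C8a' (ring C aromatic, ring D as above).

Abbreviations: TBS = tert-butyldimethylsilyl, TES = triethylsilyl, TMS = trimethylsilyl, Bpin = 4,4,5,5-tetramethyl-1,3,2-dioxaborolan-2-yl. Ar = 3-[7-acetyl-1-(TBS-oxy)-8-hydroxy-6-methylnaphthalen-2-yl]-2-(TBS-oxy)-6-ethenylphenyl, the biaryl unit made in step 10 less its formyl group.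

Assumption: the magnesium-catalysed aldol of the 3-methylbut-3-enoyl imide is taken to follow the chelated (Z)-enolate sense of induction known for N-propionyl oxazolidinones, which makes the (S)-auxiliary the one leading to (1'S,2'R).

**Route**

Step 1
Reactants: 1 2-bromo-5-methylphenol
Product: 2 3-bromo-2-hydroxy-6-methylbenzaldehyde
Conditions: MgCl2, Et3N, (CH2O)n, THF, reflux; aq. HCl
Reagents that add atoms: paraformaldehyde (formaldehyde), C=O
Why: Casnati–Skattebøl ortho-formylation delivers formaldehyde from the magnesium phenoxide only to an ortho carbon, and C6 is the one free ortho position, so the aldehyde enters between OH and CH3 while a second formaldehyde accepts the hydride.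

Step 2
Reactants: 2 3-bromo-2-hydroxy-6-methylbenzaldehyde
Product: 3 3-bromo-2-hydroxy-6-methylbenzoic acid
Conditions: NaClO2, H2NSO3H, THF/H2O, 0 → 23 °C
Reagents that add atoms: sodium chlorite, [Na+].[O-]Cl=O
Why: Lindgren chlorite oxidation converts the aldehyde into the acid, and sulfamic acid takes up the hypochlorous acid that would otherwise chlorinate the phenol ring.

Step 3
Reactants: 3 3-bromo-2-hydroxy-6-methylbenzoic acid
Product: 4 methyl 3-bromo-2-methoxy-6-methylbenzoate
Conditions: MeI (excess), K2CO3, DMF, 40 °C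
Reagents that add atoms: iodomethane, CI
Why: Williamson-type double O-methylation (carboxylate and phenoxide, both SN2 on iodomethane) gives the protected toluate needed for benzylic deprotonation.

Step 4
Reactants: 4 methyl 3-bromo-2-methoxy-6-methylbenzoate; 5 (E)-4-methoxypent-3-en-2-one
Product: 8 1-(7-bromo-1-hydroxy-8-methoxy-3-methylnaphthalen-2-yl)ethan-1-one, via lithiated toluate 6 (not isolated), via Michael–Dieckmann adduct 7 (not isolated)
Conditions: LiN(iPr)2, THF, −78 °C; then 5, −78 → 23 °C; aq. HCl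
Reagents that add atoms: none
Why: Staunton–Weinreb annulation: the ester-stabilised benzylic anion adds in conjugate fashion to the β-methoxy enone, the enolate acylates on the neighbouring ester (Dieckmann-type closure of ring A) and loss of methanol aromatises the new ring with acetyl at C2, methyl at C3 and OH at C1.

Step 5
Reactants: 8 1-(7-bromo-1-hydroxy-8-methoxy-3-methylnaphthalen-2-yl)ethan-1-one
Product: 9 1-(7-bromo-1,8-dihydroxy-3-methylnaphthalen-2-yl)ethan-1-one
Conditions: BBr3, CH2Cl2, −78 → 0 °C; MeOH, then H2O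
Reagents that add atoms: none
Why: Lewis acid ether cleavage, in which BBr3 binds the C8 methoxy oxygen and bromide removes the methyl group by SN2, while the aryl bromide and aryl ketone are inert.

Step 6
Reactants: 9 1-(7-bromo-1,8-dihydroxy-3-methylnaphthalen-2-yl)ethan-1-one
Product: 10 1-[1,8-dihydroxy-3-methyl-7-(Bpin)naphthalen-2-yl]ethan-1-one
Conditions: B2pin2, PdCl2(dppf), KOAc, 1,4-dioxane, 85 °C
Reagents that add atoms: bis(pinacolato)diboron, CC1(C)OB(OC1(C)C)B1OC(C)(C)C(C)(C)O1
Why: Miyaura borylation exchanges the C7 bromide for a pinacol boronate under the weak base KOAc, which the ketone and the phenols tolerate.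

Step 7
Reactants: 11 4-bromo-3-hydroxybenzaldehyde
Product: 12 2-bromo-5-ethenylphenol
Conditions: Ph3PCH3Br, KOtBu (excess), THF, 0 → 23 °C
Reagents that add atoms: methyltriphenylphosphonium bromide, C[P+](c1ccccc1)(c1ccccc1)c1ccccc1.[Br-]
Why: Wittig methylenation, in which excess ylide first deprotonates the phenol and then converts the aldehyde (meta to the phenoxide, so not deactivated) into the vinyl group.

Step 8
Reactants: 12 2-bromo-5-ethenylphenol
Product: 13 3-bromo-6-ethenyl-2-hydroxybenzaldehyde
Conditions: MgCl2, Et3N, (CH2O)n, THF, 65 °C, BHT (trace); aq. HCl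
Reagents that add atoms: paraformaldehyde (formaldehyde), C=O
Why: Casnati–Skattebøl ortho-formylation again has a single free ortho position, the carbon between OH and vinyl, and its mildly basic, non-radical medium leaves the styrene and the aryl bromide alone.

Step 9
Reactants: 10 1-[1,8-dihydroxy-3-methyl-7-(Bpin)naphthalen-2-yl]ethan-1-one; 13 3-bromo-6-ethenyl-2-hydroxybenzaldehyde
Product: 14 3-(7-acetyl-1,8-dihydroxy-6-methylnaphthalen-2-yl)-6-ethenyl-2-hydroxybenzaldehyde
Conditions: Pd(OAc)2, SPhos, K2CO3, 1,4-dioxane/H2O, 70 °C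
Reagents that add atoms: none
Why: Suzuki–Miyaura coupling joins C7 to C7' with a biaryl phosphine ligand that accepts ortho-oxygenated partners, carbonate is too weak a base to start a Claisen–Schmidt condensation between the acetyl and formyl groups, and the biaryl axis with only two ortho substituents rotates freely, so no stereo element arises.

Step 10
Reactants: 14 3-(7-acetyl-1,8-dihydroxy-6-methylnaphthalen-2-yl)-6-ethenyl-2-hydroxybenzaldehyde
Product: 15 3-[7-acetyl-1-(TBS-oxy)-8-hydroxy-6-methylnaphthalen-2-yl]-2-(TBS-oxy)-6-ethenylbenzaldehyde (Ar–CHO)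
Conditions: TBSCl (2.5 equiv), imidazole, DMF, 23 → 40 °C
Reagents that add atoms: tert-butyldimethylsilyl chloride, CC(C)(C)[Si](C)(C)Cl
Why: Silyl ether formation should take the C8 and C8' phenols, whereas the C1 hydroxyl, held in a six-membered hydrogen bond to the C2 acetyl group and then screened by the peri C8 silyl ether, should stay free.

Step 11
Reactants: 16 3-methylbut-3-enoic acid; 17 (4S)-4-benzyl-1,3-oxazolidin-2-one
Product: 19 (4S)-4-benzyl-3-(3-methylbut-3-enoyl)-1,3-oxazolidin-2-one, via mixed pivalic anhydride 18 (not isolated)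
Conditions: 16, t-BuCOCl, Et3N, THF, −78 → 0 °C; then 17 prelithiated with n-BuLi (THF, −78 °C), −78 → 0 °C; aq. NH4Cl
Reagents that add atoms: none
Why: Mixed-anhydride N-acylation of the lithiated oxazolidinone occurs at the less hindered carbonyl at low temperature, with too little base exposure to move the β,γ-alkene into conjugation.

Step 12
Reactants: 15 Ar–CHO; 19 (4S)-4-benzyl-3-(3-methylbut-3-enoyl)-1,3-oxazolidin-2-one
Product: 21 (4S)-4-benzyl-3-[(2R,3S)-3-Ar-3-hydroxy-2-(prop-1-en-2-yl)propanoyl]-1,3-oxazolidin-2-one, via trimethylsilyl ether 20 (not isolated)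
Conditions: MgCl2 (1 equiv), Et3N, TMSCl, EtOAc, 23 °C; then TFA (cat.), MeOH, 0 °C
Reagents that add atoms: none
Why: Evans magnesium halide-catalysed anti-aldol: soft enolisation gives the magnesium-chelated (Z)-dienolate, which reacts at its α-carbon on the face opposite the benzyl group (sets C2' as R) through a boat-like transition state that places the new oxygen anti to the isopropenyl group (sets C1' as S), and silylation of the aldolate by TMSCl pulls the reversible addition forward before acidic methanol frees the alcohol.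

Step 13
Reactants: 21 (4S)-4-benzyl-3-[(2R,3S)-3-Ar-3-hydroxy-2-(prop-1-en-2-yl)propanoyl]-1,3-oxazolidin-2-one
Product: 22 (2R,3S)-3-Ar-3-hydroxy-N-methoxy-N-methyl-2-(prop-1-en-2-yl)propanamide
Conditions: AlMe3, MeNH(OMe)·HCl, CH2Cl2, −20 → 0 °C; aq. KNaC4H4O6 (potassium sodium tartrate)
Reagents that add atoms: N,O-dimethylhydroxylamine hydrochloride, CNOC.Cl
Why: Aluminium amide transamination (Weinreb amide formation), in which the C1' aluminium alkoxide directs the amide to the exocyclic imide carbonyl and the non-basic medium leaves C2' and the isopropenyl alkene unchanged.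

Step 14
Reactants: 22 (2R,3S)-3-Ar-3-hydroxy-N-methoxy-N-methyl-2-(prop-1-en-2-yl)propanamide
Product: 23 (2R,3S)-3-Ar-N-methoxy-N-methyl-2-(prop-1-en-2-yl)-3-(triethylsilyloxy)propanamide
Conditions: TESOTf (1.3 equiv), 2,6-lutidine, CH2Cl2, −78 °C
Reagents that add atoms: triethylsilyl trifluoromethanesulfonate, CC[Si](CC)(CC)OS(=O)(=O)C(F)(F)F
Why: Silylation of the hindered secondary benzylic alcohol with the reactive silyl triflate at low temperature closes the retro-aldol and elimination pathways for the steps that follow.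

Step 15
Reactants: 23 (2R,3S)-3-Ar-N-methoxy-N-methyl-2-(prop-1-en-2-yl)-3-(triethylsilyloxy)propanamide
Product: 24 (3R,4S)-4-Ar-3-(prop-1-en-2-yl)-4-(triethylsilyloxy)butan-2-one
Conditions: MeMgBr (3.5 equiv), THF, −78 → −20 °C; aq. NH4Cl
Reagents that add atoms: methylmagnesium bromide, C[Mg]Br
Why: Weinreb ketone synthesis: the five-membered magnesium chelate stops at mono-addition, and the C2 acetyl group of the naphthalene should not compete because the first equivalent of Grignard reagent turns C1-OH into a magnesium phenoxide conjugated with and chelated to that carbonyl, which is also flanked by two ortho substituents.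

Step 16
Reactants: 24 (3R,4S)-4-Ar-3-(prop-1-en-2-yl)-4-(triethylsilyloxy)butan-2-one
Product: 25 1-[(1S,2R)-7-{7-acetyl-1-(TBS-oxy)-8-hydroxy-6-methylnaphthalen-2-yl}-8-(TBS-oxy)-3-methyl-1-(triethylsilyloxy)-1,2-dihydronaphthalen-2-yl]ethan-1-one
Conditions: second-generation Grubbs catalyst RuCl2(H2IMes)(PCy3)(=CHPh) (10 mol%), 1,4-benzoquinone (20 mol%), CH2Cl2 (5 mM), 40 °C, argon
Reagents that add atoms: none
Why: The ruthenium benzylidene exchanges onto the unhindered C4a' vinyl group, the resulting styrenyl carbene adds across the 1,1-disubstituted isopropenyl alkene in a [2+2] cycloaddition, and cycloreversion of the ruthenacyclobutane forms the C3'=C4' bond while ethene leaves the solution. The closest known reaction type is ring-closing metathesis of ortho-vinylaryl dienes to 1,2-dihydronaphthalenes with N-heterocyclic-carbene ruthenium catalysts. Ring D closes as a six-membered carbocycle by this diene metathesis, the new trisubstituted alkene being endocyclic and conjugated with ring C. No stereocentre is created: C1' (S) and C2' (R) come from the aldol of step 12 and stay untouched in the neutral, aprotic medium. The selectivity needed is ring closure in preference to migration of the isopropenyl double bond toward the C2' ketone, β-elimination of the C1' oxygen and intermolecular metathesis; high dilution, benzoquinone as a scavenger of ruthenium hydrides and the C1' triethylsilyl ether secure it.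

Step 17
Reactants: 25 tris-silyl ether of the target
Product: 26 1-[(1S,2R)-7-(7-acetyl-1,8-dihydroxy-6-methylnaphthalen-2-yl)-1,8-dihydroxy-3-methyl-1,2-dihydronaphthalen-2-yl]ethan-1-one (CNP0298944.1)
Conditions: HF·pyridine, excess pyridine, THF, 0 → 23 °C
Reagents that add atoms: none
Why: Fluoride-mediated silyl ether cleavage with pyridine-buffered HF·pyridine removes all three silyl groups near neutrality, so that the C1' hydroxyl is not lost by E1cB or acid-promoted elimination toward a fully aromatic naphthalene and C2' is not epimerised.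

**Compound list**

1 | 2-bromo-5-methylphenol | Cc1ccc(Br)c(O)c1 | starting material
2 | 3-bromo-2-hydroxy-6-methylbenzaldehyde | Cc1ccc(Br)c(O)c1C=O | intermediate
3 | 3-bromo-2-hydroxy-6-methylbenzoic acid | Cc1ccc(Br)c(O)c1C(=O)O | intermediate
4 | methyl 3-bromo-2-methoxy-6-methylbenzoate | COC(=O)c1c(C)ccc(Br)c1OC | intermediate
5 | (E)-4-methoxypent-3-en-2-one | CO/C(C)=C/C(C)=O | starting material
6 | methyl 3-bromo-6-(lithiomethyl)-2-methoxybenzoate (not isolated) | COC(=O)c1c(C[Li])ccc(Br)c1OC | intermediate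
7 | 2-acetyl-7-bromo-3,8-dimethoxy-3-methyl-3,4-dihydronaphthalen-1(2H)-one, present as its lithium enolate, diastereomer mixture (not isolated) | CC(=O)C1C(=O)c2c(OC)c(Br)ccc2CC1(C)OC | intermediate
8 | 1-(7-bromo-1-hydroxy-8-methoxy-3-methylnaphthalen-2-yl)ethan-1-one | CC(=O)c1c(C)cc2ccc(Br)c(OC)c2c1O | intermediate
9 | 1-(7-bromo-1,8-dihydroxy-3-methylnaphthalen-2-yl)ethan-1-one | CC(=O)c1c(C)cc2ccc(Br)c(O)c2c1O | intermediate
10 | 1-[1,8-dihydroxy-3-methyl-7-(4,4,5,5-tetramethyl-1,3,2-dioxaborolan-2-yl)naphthalen-2-yl]ethan-1-one | CC(=O)c1c(C)cc2ccc(B3OC(C)(C)C(C)(C)O3)c(O)c2c1O | intermediate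
11 | 4-bromo-3-hydroxybenzaldehyde | O=Cc1ccc(Br)c(O)c1 | starting material
12 | 2-bromo-5-ethenylphenol | C=Cc1ccc(Br)c(O)c1 | intermediate
13 | 3-bromo-6-ethenyl-2-hydroxybenzaldehyde | C=Cc1ccc(Br)c(O)c1C=O | intermediate
14 | 3-(7-acetyl-1,8-dihydroxy-6-methylnaphthalen-2-yl)-6-ethenyl-2-hydroxybenzaldehyde | CC(=O)c1c(C)cc2ccc(-c3ccc(C=C)c(C=O)c3O)c(O)c2c1O | intermediate
15 | 3-[7-acetyl-1-(tert-butyldimethylsilyloxy)-8-hydroxy-6-methylnaphthalen-2-yl]-2-(tert-butyldimethylsilyloxy)-6-ethenylbenzaldehyde | CC(=O)c1c(C)cc2ccc(-c3ccc(C=C)c(C=O)c3O[Si](C)(C)C(C)(C)C)c(O[Si](C)(C)C(C)(C)C)c2c1O | intermediate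
16 | 3-methylbut-3-enoic acid | C=C(C)CC(=O)O | starting material
17 | (4S)-4-benzyl-1,3-oxazolidin-2-one | O=C1N[C@@H](Cc2ccccc2)CO1 | starting material
18 | 3-methylbut-3-enoic pivalic anhydride (not isolated) | C=C(C)CC(=O)OC(=O)C(C)(C)C | intermediate
19 | (4S)-4-benzyl-3-(3-methylbut-3-enoyl)-1,3-oxazolidin-2-one | C=C(C)CC(=O)N1C(=O)OC[C@@H]1Cc1ccccc1 | intermediate
20 | (4S)-4-benzyl-3-[(2R,3S)-3-Ar-2-(prop-1-en-2-yl)-3-(trimethylsilyloxy)propanoyl]-1,3-oxazolidin-2-one (not isolated) | CC(=O)c1c(C)cc2ccc(-c3ccc(C=C)c([C@@H](O[Si](C)(C)C)[C@H](C(=O)N4C(=O)OC[C@@H]4Cc4ccccc4)C(C)=C)c3O[Si](C)(C)C(C)(C)C)c(O[Si](C)(C)C(C)(C)C)c2c1O | intermediate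
21 | (4S)-4-benzyl-3-[(2R,3S)-3-Ar-3-hydroxy-2-(prop-1-en-2-yl)propanoyl]-1,3-oxazolidin-2-one | CC(=O)c1c(C)cc2ccc(-c3ccc(C=C)c([C@@H](O)[C@H](C(=O)N4C(=O)OC[C@@H]4Cc4ccccc4)C(C)=C)c3O[Si](C)(C)C(C)(C)C)c(O[Si](C)(C)C(C)(C)C)c2c1O | intermediate
22 | (2R,3S)-3-Ar-3-hydroxy-N-methoxy-N-methyl-2-(prop-1-en-2-yl)propanamide | CC(=O)c1c(C)cc2ccc(-c3ccc(C=C)c([C@@H](O)[C@H](C(=O)N(C)OC)C(C)=C)c3O[Si](C)(C)C(C)(C)C)c(O[Si](C)(C)C(C)(C)C)c2c1O | intermediate
23 | (2R,3S)-3-Ar-N-methoxy-N-methyl-2-(prop-1-en-2-yl)-3-(triethylsilyloxy)propanamide | CC(=O)c1c(C)cc2ccc(-c3ccc(C=C)c([C@@H](O[Si](CC)(CC)CC)[C@H](C(=O)N(C)OC)C(C)=C)c3O[Si](C)(C)C(C)(C)C)c(O[Si](C)(C)C(C)(C)C)c2c1O | intermediate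
24 | (3R,4S)-4-Ar-3-(prop-1-en-2-yl)-4-(triethylsilyloxy)butan-2-one (metathesis precursor, 1'S,2'R) | CC(=O)c1c(C)cc2ccc(-c3ccc(C=C)c([C@@H](O[Si](CC)(CC)CC)[C@H](C(C)=O)C(C)=C)c3O[Si](C)(C)C(C)(C)C)c(O[Si](C)(C)C(C)(C)C)c2c1O | intermediate
25 | 1-[(1S,2R)-7-{7-acetyl-1-(tert-butyldimethylsilyloxy)-8-hydroxy-6-methylnaphthalen-2-yl}-8-(tert-butyldimethylsilyloxy)-3-methyl-1-(triethylsilyloxy)-1,2-dihydronaphthalen-2-yl]ethan-1-one | CC(=O)c1c(C)cc2ccc(-c3ccc4c(c3O[Si](C)(C)C(C)(C)C)[C@@H](O[Si](CC)(CC)CC)[C@H](C(C)=O)C(C)=C4)c(O[Si](C)(C)C(C)(C)C)c2c1O | intermediate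
26 | 1-[(1S,2R)-7-(7-acetyl-1,8-dihydroxy-6-methylnaphthalen-2-yl)-1,8-dihydroxy-3-methyl-1,2-dihydronaphthalen-2-yl]ethan-1-one | CC(=O)c1c(C)cc2ccc(-c3ccc4c(c3O)[C@@H](O)[C@H](C(C)=O)C(C)=C4)c(O)c2c1O | target

**Step count and risks**

Total step count: 17. Longest linear sequence: 14 steps (steps 1–6, 9, 10, 12–17).

Steps most likely to fail:

1. Step 12 (anti-aldol). Addition of the magnesium dienolate to the di-ortho-substituted aldehyde may be slow, so that retro-aldol equilibration erodes the anti selectivity, the dienolate reacts at its γ-carbon, or Et3N moves the β,γ-alkene of the imide into conjugation. The fallback sets out from 15 and 19 and returns at 21. Imide 19 is enolised with Bu2BOTf and iPr2NEt (CH2Cl2, −78 → 0 °C) to the (Z)-dibutylboron dienolate F1. F1 is added at −78 °C to aldehyde 15 precomplexed with Et2AlCl. This stoichiometric, Lewis acid-mediated aldol runs through an open transition state on the boron-chelated enolate; it should use the same enolate face and give the anti relationship, and a pH 7 buffer/methanol work-up should give hydroxy imide 21 directly.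

2. Step 16 (ring-closing metathesis). The isopropenyl alkene, flanked by two silyl ethers, may fail to engage the styrenyl carbene so that dimerisation at the vinyl group takes over, or ruthenium hydrides may move the isopropenyl double bond into conjugation with the C2' ketone. The fallback sets out from 24 and returns at 26. The three silyl groups are removed first (HF·pyridine, pyridine, THF) to give the free (1'S,2'R) diene F2. Metathesis of this less crowded substrate with the second-generation Hoveyda–Grubbs catalyst RuCl2(H2IMes)(=CH-C6H4-2-OiPr) and benzoquinone should give target 26 directly, since ruthenium carbenes tolerate phenols and secondary alcohols. The ring-closed, elimination-prone product then never meets fluoride.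

3. Step 15 (methyl ketone formation). The Grignard reagent may add to the C2 acetyl group of the naphthalene, or deprotonate C2' so that the isopropenyl double bond migrates. The fallback sets out from 21 and returns at 24. Silylation (TESOTf, 2,6-lutidine, CH2Cl2, −78 °C) gives the triethylsilyl-protected imide F3. Lithium ethanethiolate (EtSH, n-BuLi, THF, 0 °C) displaces the auxiliary to give the S-ethyl thioester F4. Fukuyama coupling of F4 with MeZnI and PdCl2(PPh3)2 (toluene/THF, 23 °C), which leaves ketones untouched, should give methyl ketone 24.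

Further compounds

F1 | step 12 | (Z)-dibutylboron dienolate of imide 19 | C=C(C)/C=C(\OB(CCCC)CCCC)N1C(=O)OC[C@@H]1Cc1ccccc1
F2 | step 16 | fully desilylated diene, (3R,4S)-4-[3-(7-acetyl-1,8-dihydroxy-6-methylnaphthalen-2-yl)-6-ethenyl-2-hydroxyphenyl]-4-hydroxy-3-(prop-1-en-2-yl)butan-2-one | CC(=O)c1c(C)cc2ccc(-c3ccc(C=C)c([C@@H](O)[C@H](C(C)=O)C(C)=C)c3O)c(O)c2c1O
F3 | step 15 | (4S)-4-benzyl-3-[(2R,3S)-3-Ar-2-(prop-1-en-2-yl)-3-(triethylsilyloxy)propanoyl]-1,3-oxazolidin-2-one | CC(=O)c1c(C)cc2ccc(-c3ccc(C=C)c([C@@H](O[Si](CC)(CC)CC)[C@H](C(=O)N4C(=O)OC[C@@H]4Cc4ccccc4)C(C)=C)c3O[Si](C)(C)C(C)(C)C)c(O[Si](C)(C)C(C)(C)C)c2c1O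
F4 | step 15 | S-ethyl (2R,3S)-3-Ar-2-(prop-1-en-2-yl)-3-(triethylsilyloxy)propanethioate | CC(=O)c1c(C)cc2ccc(-c3ccc(C=C)c([C@@H](O[Si](CC)(CC)CC)[C@H](C(=O)SCC)C(C)=C)c3O[Si](C)(C)C(C)(C)C)c(O[Si](C)(C)C(C)(C)C)c2c1O
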